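# A 2β,3β,13-trihydroxy C19 gibberellin lactone by an intramolecular (4+3) cycloaddition: synthesis design

Gibberellin numbering (C1 to C19) is used throughout. α is the face of the 19,10-lactone bridge and β is the face of H5. The target, compound 39, is the gibberellin that carries the number eight in the A series.

## The problem

The target 39 is a tetracarbocycle in which ring A is spanned by the 19,10-lactone between C4 and C10, the five-membered ring B is trans-fused to ring A at C5–C10, and rings C and D form a bicyclo[3.2.1]octane that shares C8–C9 with ring B. Nine stereocentres must be set (C2, C3, C4, C5, C6, C8, C9, C10 and C13), four of them fully substituted (C4, C8, C10 and C13). The lactone makes ring A a rigid bicycle, so C4 dictates C10 and the bridge decides the face on which C5, C2 and C3 are functionalised. C6 can be epimerised next to its carboxyl and the natural arrangement, with C7 trans to C4 on ring B, should be the stable one, whereas C8, C9 and C13 have no such handle and must come from the ring-forming event itself. Three groupings are fragile: the tertiary C13 alcohol next to the C16 methylene rearranges in strong acid, the lactone oxygen on C10 is lost by β-elimination as soon as an enolate forms at C9, and the 3β-hydroxyl β to the lactone carbonyl can epimerise by retro-aldol cleavage in strong base. The cis-diol and the C7 acid therefore travel protected for most of the route. The feature that opens the molecule is the seven-membered ring C8–C9–C11–C12–C13–C16–C15, bridged by C14, with oxygen on the bridgehead C13, the exocyclic carbon on C16 and ring B attached at C8–C9. Such a ring is the adduct of a three-carbon cation across C8 and C13 of a 1-oxygenated cyclopentadiene made of the ring D carbons.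

## Retrosynthesis

End game, 39 back to 33. No skeletal bond is cut here. The acid is carried as methyl ester 38, the diol as an acetonide and the C13 alcohol as a silyl ether in 37. The C16 methylene is traced to allylsilane 36, because an exocyclic alkene next to the C13 oxygen would not survive the earlier steps, whereas the endocyclic C15=C16 allylsilane does and moves outward only when acid is applied. A ketone is added retrosynthetically at C11 in 33 and reached through alcohol 34 and thionocarbonate 35. It is the price of the key step and is deleted by radical deoxygenation. The forward steps must reduce it at once, because in 33 it lies β to the lactone oxygen.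

Key disconnection, 33 back to 31. C8–C9 and C12–C13 are cut together. This opens rings B and C and removes C8, C9 and C13 as stereocentres. It leaves a bicyclic lactone that carries a cyclopentadiene on C6 and a three-carbon cation precursor on C10. The neighbouring cuts are an aldol at C12–C13 after a separate ring B closure, or a Diels–Alder route to a bicyclo[2.2.1] system followed by ring expansion. Both need more steps and build the bridgehead oxygen less directly. The forward reaction has to release cation 32 without ever forming an enolate at C9. For that reason the leaving group sits on C9 and the enol derivative on the C12 side, as a 2-silyloxyallyl chloride, and not the reverse. It must also place the new carbocycle on the α face of the forming ring B.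

Precursor assembly, 31 back to 27. No carbon–carbon bond is cut. Both enol ethers of 31 come from diketone 29 in one soft enolisation, through the kinetic diene 30. Ketone 29 comes from alcohol 28 and that from the protected chlorohydrin 27. Ring D is held as a 4-substituted 2-(silylmethyl)cyclopent-2-enone, so that C6–H stays an ordinary ester α-hydrogen. A ring alkene conjugated through C8 would make this hydrogen doubly activated and divert silylation to an exocyclic trienol ether. The forward step must enolise the methyl ketone toward C12 and bring the diene into the 1-silyloxy form.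

Ring D decoration and ring A diol, 27 back to 21. C16–C17 is cut to α-iodoenone 26 and a silylmethylzinc reagent. A cross-coupling is preferred over enolate alkylation because it needs no base near C6. The diol acetonide is traced through diol 25 and alkene 24 to the 3β-alcohol 23. Dihydroxylation is placed at the iodoenone stage because no other reactive alkene is present there. Iodoenone 23 comes from enone 22, and the C13 oxygen of 22 from allylic oxidation of cyclopentene 21. The precursor 21 has lost two oxygens, the C17 carbon and two stereocentres.

C6–C8 bond, 21 back to 15 and 16. The bond is cut as an Ireland–Claisen rearrangement of ester 17, made from acid 15 and (S)-cyclopent-2-en-1-ol 16. C6 hangs on a carbon flanked by two quaternary centres, so intermolecular alkylation of its enolate would be slow and unselective. The sigmatropic route forms the bond intramolecularly through ketene acetal 18 and silyl ester 19. It sets C6 by chirality transfer in acid 20, which is esterified to 21. The cut removes all five ring D carbons and leaves a bicyclic lactone acid.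

C5–C6 bond, 15 back to 12. The acetic acid arm comes from the allyl group of 13 through aldehyde 14. The allyl group is attached by radical allylation of the bridge iodide 12. A radical is the only practical reactive intermediate at this bridging carbon, where displacement and enolate chemistry are both closed. The forward step must deliver the new bond to the lactone face, and the axial 3β-hydroxyl of 12 is there to shield the other one.

C10 side arm, 12 back to 8. No carbon is added or removed. The C9 chloride and C11 oxygen are traced through silyl ether 11 and chlorohydrin 10 to the propenyl group of 9, and that to the allyl group of iodolactone 8. Halohydrin formation puts the halogen on C9, whereas epoxide opening would put it on C11.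

Ring A, 8 back to 1 and 2. C10–O and C5–I are cut by iodolactonisation of enone amide 7, which also releases the auxiliary. The C4–methyl bond is cut to a Birch reductive alkylation of benzamide 5 through diene 6, in which the prolinol ether sets C4. Amide 5 comes from bromo amide 4 by cross-coupling, and 4 from acid 1 and amine 2 through acid chloride 3. An aromatic ring is chosen over a cyclohexanedione because it delivers the C10 arm, C18, C19 and the C3 oxygen in four steps with C4 under auxiliary control.

## Roads not taken

Alternative 1: ring B contraction of a steviol derivative. The cut is the C6–C8 bond, formed at the expense of C7–C8. The forward sequence starts from steviol A2 , which is esterified and given an equatorial bromide on C6 and an equatorial hydroxyl on C7. Ionisation of the bromide lets C8 shift from C7 to C6 in a semipinacol manner. This contracts ring B and releases C7 as the formyl group of aldehyde A1 . Merits: with A2 the rings C and D, the C13 hydroxyl, the C16 methylene and the centres C4, C5, C8, C9 and C13 are bought. The shift copies the biosynthesis, and the equatorial bromide has the migrating ring bond antiperiplanar. For rings B to D this road is far shorter than the chosen one. Weak points: A1 still carries the C20 methyl, which must be oxidised at an unactivated angular position, excised and replaced by the lactone oxygen on C10. Ring A of A1 has no functionality at C1 to C3, so the 2β,3β-diol would need C–H oxidation or a multi-step desaturation. Comparison: the chosen plan cannot match this economy for rings B to D. What it sets against it is a ring A that carries the lactone, the C3 oxygen and no C20 from the fourth step on, and independence from a natural diterpenoid.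

Alternative 2: sugar lactone and Ireland–Claisen ring contraction. The cut is C4–C5. In the forward key step the silyl ketene acetal of a pentose-derived six-membered lactone, whose ring oxygen sits on C1 of a preformed B/C/D part with a C5=C10 alkene, rearranges. The shift forms C4–C5, closes ring A and opens the lactone to the C19 acid A3 . Merits: the diol and the absolute configuration come from the chiral pool, C4 and C5 are set in one step, and the acid is placed for lactonisation onto C10. In this respect the road is better than the chosen plan, which needs an auxiliary and a late dihydroxylation. Weak points: the B/C/D tricycle with the bridgehead oxygen must be made first, and this road offers nothing for it. The lactone enolate carries a β-alkoxy group and can eliminate. The contraction must pass through a boat-like transition state on a hindered tetrasubstituted alkene. Acid A3 still needs a separate lactonisation onto the 1(10)-alkene in the presence of the C16 methylene. Comparison: this road solves the ring A stereochemistry more elegantly but leaves the harder half of the molecule open. The chosen plan builds that half in its key step and pays for it with a longer ring A sequence.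

Alternative 3: reductive aldol closure of ring A. The cut is C3–C4. In the forward key step [(Ph3P)CuH]6 adds hydride to the C18 methylene of an α-methylene lactone, and the resulting C4 copper enolate adds to a C3 aldehyde to give ester A4 . Merits: ester A4 is two deprotections from the target, against six steps after the key step in the chosen plan. The conditions tolerate the isolated methylene and the free C13 alcohol. In convergence and end-game length this road is better. Weak points: the substrate is the complete B/C/D lactone with a β-silyloxy aldehyde chain, which is a long synthesis in itself. The aldol must deliver the 3β-alcohol and the C4 configuration in a bridged closure for which no control element is evident. The adduct can revert by retro-aldol, and the aldehyde can lose its β-silyloxy group. Comparison: the chosen plan accepts a longer end game. In exchange its key step makes two rings and three stereocentres from a precursor assembled from simple pieces, and its ring A stereocentres are set under known control.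

Key step: step 23

## Route

Remark 1: the (R)-prolinol methyl ether amide is assumed to direct methylation of the Birch enolate to the face that gives the C4 configuration drawn in 6. If the sense is the opposite, the (S)-amine is used and nothing else changes.

Remark 2: (S)-cyclopent-2-en-1-ol, compound 16, is treated as a purchasable building block.

Remark 3: C9 and C11 of the C10 side arm are carried as diastereomer mixtures, because C11 is later oxidised and C9 becomes trigonal in 32. The C11 carbinol of 34 and 35 is also immaterial. The SMILES leave these centres open.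

Step 1
Reactants: 1 5-bromo-2-methoxybenzoic acid; 2 (R)-2-(methoxymethyl)pyrrolidine
Product: 4 (R)-(5-bromo-2-methoxyphenyl)[2-(methoxymethyl)pyrrolidin-1-yl]methanone, via acid chloride 3 (not isolated)
Conditions: (COCl)2, cat. DMF, CH2Cl2, 0 °C to rt; then 2, Et3N, CH2Cl2, 0 °C
Reagents that add atoms: none
Why: Amide formation through the acid chloride attaches the auxiliary that later controls C4; no stereocentre is formed.

Step 2
Reactants: 4 bromo amide
Product: 5 (R)-(5-allyl-2-methoxyphenyl)[2-(methoxymethyl)pyrrolidin-1-yl]methanone
Conditions: allylSnBu3, Pd(PPh3)4 (5 mol %), toluene, 100 °C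
Reagents that add atoms: allyltributylstannane C=CC[Sn](CCCC)(CCCC)CCCC
Why: Stille coupling of the aryl bromide; the allyl group supplies C9, C11 and C12 and sits para to the methoxy group, the position that becomes C10.

Step 3
Reactants: 5 allyl amide
Product: 7 (S)-4-allyl-2-methyl-2-{[(R)-2-(methoxymethyl)pyrrolidin-1-yl]carbonyl}cyclohex-3-en-1-one, via Birch diene 6 (not isolated)
Conditions: K, NH3/THF, t-BuOH (1 equiv), −78 °C; MeI, −78 °C; then 1 M HCl, MeOH, rt
Reagents that add atoms: iodomethane CI; water O
Why: Asymmetric Birch reduction–alkylation: the amide enolate is methylated at C4 on the face left open by the chelated methoxymethyl arm, and dilute acid hydrolyses the enol ether to the C3 ketone. The isolated allyl alkene is not reduced, and the C5=C10 alkene cannot move into conjugation across the quaternary C4.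

Step 4
Reactants: 7 enone amide
Product: 8 5-allyl-8-iodo-1-methyl-6-oxabicyclo[3.2.1]octane-2,7-dione (19,10-lactone across ring A; C3 ketone; 5β-iodide; allyl on C10)
Conditions: I2, THF/H2O, rt, dark
Reagents that add atoms: iodine II; water O
Why: Iodolactonisation of the tertiary amide: the iodonium ion on the trisubstituted C5=C10 alkene is opened at the tertiary C10 by the amide oxygen, and water hydrolyses the iminium lactone and frees the auxiliary. The bridge forces O10 cis to C19 and leaves iodine anti on C5.

Step 5
Reactants: 8 allyl iodolactone
Product: 9 (E)-prop-1-enyl iodolactone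
Conditions: RuHCl(CO)(PPh3)3 (5 mol %), toluene, 80 °C
Reagents that add atoms: none
Why: Ruthenium hydride alkene isomerisation by one position; it must stop at C9=C11 because C10 is quaternary.

Step 6
Reactants: 9 propenyl iodolactone
Product: 10 chlorohydrin (C9 chloride; C11 hydroxyl)
Conditions: NCS, acetone/H2O, rt
Reagents that add atoms: N-chlorosuccinimide O=C1CCC(=O)N1Cl; water O
Why: Chlorohydrin formation with anti addition: water opens the chloronium ion at C11, away from the quaternary C10 and its electron-withdrawing lactone oxygen, so chlorine stays on C9. Epoxide opening would give the opposite regiochemistry.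

Step 7
Reactants: 10 chlorohydrin
Product: 11 triethylsilyl ether of 10
Conditions: TESCl, imidazole, DMF, rt
Reagents that add atoms: chlorotriethylsilane CC[Si](Cl)(CC)CC
Why: Silylation of the secondary alcohol keeps the chlorohydrin from closing to an epoxide in the basic steps that follow.

Step 8
Reactants: 11 keto iodolactone
Product: 12 3β-alcohol (axial hydroxyl on C3)
Conditions: LiBH(s-Bu)3, THF, −78 °C
Reagents that add atoms: none
Why: Bulky borohydride reduction: the axial iodide on C5 blocks the β face of the carbonyl, so hydride enters from the α side and gives the axial 3β-alcohol. This hydroxyl shields the β face of C5 in step 9 and is the leaving group for the 2-ene in step 16.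

Step 9
Reactants: 12 iodo alcohol
Product: 13 5-allyl lactone (allyl on C5 syn to the lactone bridge; H5 β)
Conditions: allylSnBu3, AIBN, benzene, 80 °C
Reagents that add atoms: allyltributylstannane C=CC[Sn](CCCC)(CCCC)CCCC
Why: Keck radical allylation: the C5 bridge radical is trapped on the face over the flat lactone, away from the syn-axial 3β-hydroxyl and H1β. This sets C5 and brings in C6 and C7; the secondary chloride is inert to tin radicals.

Step 10
Reactants: 13 allyl lactone
Product: 15 C5 acetic acid (C7 carboxylic acid), via aldehyde 14 (not isolated)
Conditions: O3, CH2Cl2/MeOH, −78 °C; PPh3; then NaClO2, NaH2PO4, 2-methyl-2-butene, t-BuOH/H2O, rt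
Reagents that add atoms: ozone [O-][O+]=O; sodium chlorite [Na+].[O-]Cl=O
Why: Ozonolysis followed by Pinnick oxidation shortens the allyl group to the C6–C7 acid without touching the chloride, the silyl ether or the lactone.

Step 11
Reactants: 15 acid; 16 (S)-cyclopent-2-en-1-ol
Product: 17 (S)-cyclopent-2-enyl ester of 15
Conditions: DCC, DMAP (cat.), CH2Cl2, 0 °C to rt
Reagents that add atoms: none
Why: Steglich esterification with retention at the carbinol carbon; the hindered axial 3β-hydroxyl does not compete with 16 used in excess.

Step 12
Reactants: 17 cyclopentenyl ester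
Product: 20 2-(cyclopent-2-enyl)acetic acid with C6 and C8 set, via silyl ketene acetal 18 (not isolated), via silyl ester 19 (not isolated)
Conditions: LiN(i-Pr)2, Me3SiCl/Et3N, THF, −78 °C to 50 °C; aq. citric acid, MeOH
Reagents that add atoms: none
Why: Ireland–Claisen rearrangement: the E ketene acetal from kinetic enolisation in THF reacts suprafacially through a chair in which ring A points away from the cyclopentene, and the Z isomer would reach the same product through a boat. C6 is set by chirality transfer from the carbinol carbon of 16 (C8 is set too and erased in step 22), and the hindered C6–C8 bond forms intramolecularly.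

Step 13
Reactants: 20 acid
Product: 21 methyl ester of 20
Conditions: Me3SiCHN2, toluene/MeOH, 0 °C
Reagents that add atoms: (trimethylsilyl)diazomethane C[Si](C)(C)C=[N+]=[N-]
Why: Base-free esterification with the diazoalkane leaves C6 and the lactone untouched.

Step 14
Reactants: 21 cyclopentene
Product: 22 4-substituted cyclopent-2-enone (C13 ketone; C15=C16)
Conditions: Rh2(cap)4 (dirhodium tetrakis(caprolactamate), 1 mol %), t-BuOOH, K2CO3, CH2Cl2, rt
Reagents that add atoms: tert-butyl hydroperoxide CC(C)(C)OO
Why: Dirhodium-catalysed allylic oxidation with the hydroperoxide: hydrogen is abstracted from the unhindered C13 methylene and oxygen is delivered to the same end of the allyl radical, away from the branched C8.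

Step 15
Reactants: 22 enone
Product: 23 2-iodo enone (iodine on C16)
Conditions: I2, pyridine, CH2Cl2, rt
Reagents that add atoms: iodine II
Why: α-Iodination of the enone by conjugate addition of pyridine, iodination of the enolate and elimination.

Step 16
Reactants: 23 3β-alcohol
Product: 24 2-ene (C2=C3)
Conditions: Martin sulfurane, CH2Cl2, rt
Reagents that add atoms: none
Why: Dehydration with the sulfurane by anti elimination of the axial 3β-hydroxyl and the axial H2α; C4 is quaternary, so only the 2-ene can form.

Step 17
Reactants: 24 2-ene
Product: 25 2β,3β-diol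
Conditions: OsO4 (5 mol %), NMO, acetone/H2O, 0 °C
Reagents that add atoms: N-methylmorpholine N-oxide C[N+]1([O-])CCOCC1; water O
Why: Upjohn dihydroxylation: the electron-poor iodoenone reacts much more slowly than the isolated cis-alkene. Osmium adds to the face anti to the lactone bridge, where only H5 points over the alkene, giving the 2β,3β-diol.

Step 18
Reactants: 25 diol
Product: 26 2,3-acetonide
Conditions: 2-methoxypropene, PPTS (cat.), CH2Cl2, 0 °C
Reagents that add atoms: 2-methoxypropene C=C(C)OC
Why: Acetonide formation by acetal exchange under anhydrous mild acid, which the triethylsilyl ether survives; it also locks the 3β-hydroxyl against retro-aldol epimerisation.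

Step 19
Reactants: 26 iodoenone
Product: 27 2-(trimethylsilylmethyl) enone (C17 attached to C16)
Conditions: Me3SiCH2ZnI (from Me3SiCH2I, Zn, THF), Pd(PPh3)4 (5 mol %), THF, 50 °C
Reagents that add atoms: (trimethylsilylmethyl)zinc iodide C[Si](C)(C)C[Zn]I
Why: Negishi coupling of the α-iodoenone with the silylmethylzinc reagent installs C17 as a latent allylsilane; the unactivated secondary chloride does not add to zerovalent palladium under these conditions.

Step 20
Reactants: 27 silyl ether
Product: 28 free chlorohydrin (C11 hydroxyl)
Conditions: HF·pyridine, pyridine, THF, 0 °C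
Reagents that add atoms: none
Why: Buffered fluoride cleaves the secondary triethylsilyl ether; the allylsilane, the acetonide and the enone are stable to it.

Step 21
Reactants: 28 chlorohydrin
Product: 29 α-chloro methyl ketone (C9 chloride; C11 ketone)
Conditions: Dess–Martin periodinane, NaHCO3, CH2Cl2, 0 °C to rt
Reagents that add atoms: none
Why: Dess–Martin oxidation under buffered, non-enolising conditions, so the acidic C9–H next to the lactone oxygen is not disturbed.

Step 22
Reactants: 29 diketone
Product: 31 bis(silyl enol ether): 1-silyloxycyclopentadiene with C10 arm CHCl–C(OTBS)=CH2, via kinetic diene 30 (not isolated)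
Conditions: TBSOTf, Et3N, CH2Cl2, −78 to 0 °C; then rt
Reagents that add atoms: tert-butyldimethylsilyl trifluoromethanesulfonate CC(C)(C)[Si](C)(C)OS(=O)(=O)C(F)(F)F
Why: Soft enolisation of both ketones: the methyl ketone loses a proton from C12 because C9–H is neopentyl and shielded, giving the 2-silyloxyallyl chloride. The cyclopentenone gives the cross-conjugated dienol ether 30, which equilibrates at room temperature by 1,5-hydrogen shifts to the conjugated isomers, among them 31 with C8 as diene terminus.

Step 23
Reactants: 31 bis(silyl enol ether)
Product: 33 pentacyclic 11-ketone with C15=C16 allylsilane and C13 silyl ether, via silyloxyallyl cation 32 (not isolated)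
Conditions: AgOSO2CF3 (1.2 equiv), 2,6-di-tert-butyl-4-methylpyridine, CH2Cl2, −78 to 0 °C; aq. NaHCO3
Reagents that add atoms: none
Why: Proposed new method: monovalent silver removes the C9 chloride of 31 and gives the 2-silyloxyallyl cation 32 (C9–C11–C12) without base, so no enolate ever sits next to the C10 lactone oxygen. The closest known reactions are the silver-promoted (4+3) cycloadditions of 2-silyloxyallyl chlorides with cyclopentadiene and furan and the intramolecular (4+3) reactions of oxyallyl cations from α-chloro ketones with tethered furans and dienes; a tethered 1-silyloxycyclopentadiene has not been used. C8, the vinylogous terminus of the silyl dienol ether, attacks C9 and closes ring B as a five-membered ring in a 5-exo mode along the tether C10–C5–C6, concerted or not. The C11 silyl enol ether then adds through C12 to the C13 silyloxycarbenium ion in a 6-(enolendo)-exo closure that forms ring C and leaves C14 as the bridge, and loss of silicon from O11 gives the ketone. C13 is fixed by the one-atom bridge once C8 is set, and C9 is tied to C8 because C11 and C14 must lie on the same face of ring B, so one choice remains: the face of the forming ring B that carries the new carbocycle. The α face is expected because it is flanked only by the lactone oxygen on C10 and H6, while the β face carries C1 and the C6 ester placed there in step 12. Only the 1-silyloxy isomer has C8 as a nucleophilic terminus, and its isomers are drawn into it by 1,5-hydrogen shifts as it is consumed. Closure of C12 onto C15 is disfavoured because C13 is the oxocarbenium carbon and C15 is neopentyl.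

Step 24
Reactants: 33 11-ketone
Product: 34 11-alcohol
Conditions: NaBH4, MeOH/CH2Cl2, −20 °C
Reagents that add atoms: none
Why: Borohydride reduction removes at once the ketone that lies β to the lactone oxygen; the carbinol configuration is immaterial.

Step 25
Reactants: 34 alcohol
Product: 35 O-phenyl thionocarbonate
Conditions: PhOC(S)Cl, pyridine, DMAP (cat.), CH2Cl2, rt
Reagents that add atoms: O-phenyl chlorothionoformate S=C(Cl)Oc1ccccc1
Why: Thioacylation of the secondary alcohol, the first half of the Barton–McCombie deoxygenation.

Step 26
Reactants: 35 thionocarbonate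
Product: 36 C11 methylene compound (allylsilane; C13 silyl ether; acetonide; methyl ester)
Conditions: Bu3SnH, AIBN, toluene, 90 °C
Reagents that add atoms: none
Why: Barton–McCombie radical deoxygenation; the C11 radical has no β leaving group, and the allylsilane and lactone are inert to tin hydride.

Step 27
Reactants: 36 allylsilane
Product: 37 16-methylene compound (13-O-silyl ether 2,3-acetonide 7-methyl ester of 39)
Conditions: CF3CO2H, CH2Cl2, −20 to 0 °C
Reagents that add atoms: none
Why: Protodesilylation of the allylsilane (SE2'): the proton adds to C15 and silicon leaves from C17, so the alkene moves to the exocyclic position. The silyl ether on O13 slows the acid-induced 1,2-shift of the 13-oxygenated 16-ene; partial loss of the acetonide here is harmless.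

Step 28
Reactants: 37 protected ester
Product: 38 7-methyl ester of 39 (free 2β,3β,13-triol)
Conditions: HF (48% aq), MeCN, rt
Reagents that add atoms: none
Why: Aqueous hydrogen fluoride cleaves the tertiary silyl ether and hydrolyses the acetonide; the medium is too weakly acidic to protonate the methylene.

Step 29
Reactants: 38 methyl ester
Product: 39 target acid: 2β,3β,13-trihydroxy-20-norgibberell-16-ene-7,19-dioic acid 19,10-lactone
Conditions: LiSPr, HMPA, 0 °C; then aq. HCl to pH 3
Reagents that add atoms: none
Why: SN2 demethylation of the methyl ester by thiolate, a standard way to free gibberellin acids; the lactone oxygen sits on a tertiary carbon and cannot be dealkylated. Thiolate at 0 °C is too weak a base to start retro-aldol epimerisation at C3, and C6 already has its thermodynamically preferred configuration.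

## Compound list

1 | 5-bromo-2-methoxybenzoic acid | COc1ccc(Br)cc1C(=O)O | starting material
2 | (R)-2-(methoxymethyl)pyrrolidine | COC[C@H]1CCCN1 | starting material
3 | 5-bromo-2-methoxybenzoyl chloride | COc1ccc(Br)cc1C(=O)Cl | intermediate
4 | (R)-(5-bromo-2-methoxyphenyl)[2-(methoxymethyl)pyrrolidin-1-yl]methanone | COC[C@H]1CCCN1C(=O)c1cc(Br)ccc1OC | intermediate
5 | (R)-(5-allyl-2-methoxyphenyl)[2-(methoxymethyl)pyrrolidin-1-yl]methanone | COC[C@H]1CCCN1C(=O)c1cc(CC=C)ccc1OC | intermediate
6 | [(1S)-5-allyl-2-methoxy-1-methylcyclohexa-2,5-dien-1-yl][(R)-2-(methoxymethyl)pyrrolidin-1-yl]methanone | COC[C@H]1CCCN1C(=O)[C@@]1(C)C=C(CC=C)CC=C1OC | intermediate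
7 | (2S)-4-allyl-2-methyl-2-{[(R)-2-(methoxymethyl)pyrrolidin-1-yl]carbonyl}cyclohex-3-en-1-one | COC[C@H]1CCCN1C(=O)[C@@]1(C)C=C(CC=C)CCC1=O | intermediate
8 | 5-allyl-8-iodo-1-methyl-6-oxabicyclo[3.2.1]octane-2,7-dione (19,10-lactone, 3-ketone, 5β-iodide anti to the lactone oxygen, allyl on C10) | I[C@H]1[C@](C)(C(=O)O2)C(=O)CC[C@@]12CC=C | intermediate
9 | (E)-prop-1-enyl analogue of 8 | I[C@H]1[C@](C)(C(=O)O2)C(=O)CC[C@@]12/C=C/C | intermediate
10 | chlorohydrin: C10 arm CH(Cl)–CH(OH)–CH3, anti adduct, both facial isomers | I[C@H]1[C@](C)(C(=O)O2)C(=O)CC[C@@]12C(Cl)C(C)O | intermediate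
11 | triethylsilyl ether of 10 | I[C@H]1[C@](C)(C(=O)O2)C(=O)CC[C@@]12C(Cl)C(C)O[Si](CC)(CC)CC | intermediate
12 | 3β-alcohol of 11 (axial hydroxyl syn to the C5 iodide) | I[C@H]1[C@](C)(C(=O)O2)[C@@H](O)CC[C@@]12C(Cl)C(C)O[Si](CC)(CC)CC | intermediate
13 | 5-allyl lactone (allyl syn to the lactone bridge, H5 β) | C=CC[C@@H]1[C@](C)(C(=O)O2)[C@@H](O)CC[C@@]12C(Cl)C(C)O[Si](CC)(CC)CC | intermediate
14 | C7 aldehyde (C5–CH2–CHO) | O=CC[C@@H]1[C@](C)(C(=O)O2)[C@@H](O)CC[C@@]12C(Cl)C(C)O[Si](CC)(CC)CC | intermediate
15 | C7 acid (C5–CH2–CO2H) | OC(=O)C[C@@H]1[C@](C)(C(=O)O2)[C@@H](O)CC[C@@]12C(Cl)C(C)O[Si](CC)(CC)CC | intermediate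
16 | (S)-cyclopent-2-en-1-ol | O[C@@H]1C=CCC1 | starting material
17 | (S)-cyclopent-2-enyl ester of 15 | O=C(O[C@@H]1C=CCC1)C[C@@H]1[C@](C)(C(=O)O2)[C@@H](O)CC[C@@]12C(Cl)C(C)O[Si](CC)(CC)CC | intermediate
18 | (E)-trimethylsilyl ketene acetal of 17 (3-O-trimethylsilyl) | C[Si](C)(C)O/C(O[C@@H]1C=CCC1)=C/[C@@H]1[C@](C)(C(=O)O2)[C@@H](O[Si](C)(C)C)CC[C@@]12C(Cl)C(C)O[Si](CC)(CC)CC | intermediate
19 | trimethylsilyl ester of 20 (3-O-trimethylsilyl) | C[Si](C)(C)OC(=O)[C@H]([C@H]1C=CCC1)[C@@H]2[C@](C)(C(=O)O3)[C@@H](O[Si](C)(C)C)CC[C@@]23C(Cl)C(C)O[Si](CC)(CC)CC | intermediate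
20 | Claisen acid: C6 bears CO2H, H and cyclopent-2-enyl (C8) | OC(=O)[C@H]([C@H]1C=CCC1)[C@@H]2[C@](C)(C(=O)O3)[C@@H](O)CC[C@@]23C(Cl)C(C)O[Si](CC)(CC)CC | intermediate
21 | methyl ester of 20 | COC(=O)[C@H]([C@H]1C=CCC1)[C@@H]2[C@](C)(C(=O)O3)[C@@H](O)CC[C@@]23C(Cl)C(C)O[Si](CC)(CC)CC | intermediate
22 | 4-substituted cyclopent-2-enone (C13 ketone) | COC(=O)[C@H]([C@H]1C=CC(=O)C1)[C@@H]2[C@](C)(C(=O)O3)[C@@H](O)CC[C@@]23C(Cl)C(C)O[Si](CC)(CC)CC | intermediate
23 | 2-iodo enone (iodine on C16) | COC(=O)[C@H]([C@H]1C=C(I)C(=O)C1)[C@@H]2[C@](C)(C(=O)O3)[C@@H](O)CC[C@@]23C(Cl)C(C)O[Si](CC)(CC)CC | intermediate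
24 | 2-ene of ring A | COC(=O)[C@H]([C@H]1C=C(I)C(=O)C1)[C@@H]2[C@](C)(C(=O)O3)C=CC[C@@]23C(Cl)C(C)O[Si](CC)(CC)CC | intermediate
25 | 2β,3β-diol | COC(=O)[C@H]([C@H]1C=C(I)C(=O)C1)[C@@H]2[C@](C)(C(=O)O3)[C@@H](O)[C@@H](O)C[C@@]23C(Cl)C(C)O[Si](CC)(CC)CC | intermediate
26 | 2β,3β-acetonide | COC(=O)[C@H]([C@H]1C=C(I)C(=O)C1)[C@@H]2[C@](C)(C(=O)O3)[C@H]4OC(C)(C)O[C@H]4C[C@@]23C(Cl)C(C)O[Si](CC)(CC)CC | intermediate
27 | 2-(trimethylsilylmethyl) enone | COC(=O)[C@H]([C@H]1C=C(C[Si](C)(C)C)C(=O)C1)[C@@H]2[C@](C)(C(=O)O3)[C@H]4OC(C)(C)O[C@H]4C[C@@]23C(Cl)C(C)O[Si](CC)(CC)CC | intermediate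
28 | free chlorohydrin (C11 hydroxyl) | COC(=O)[C@H]([C@H]1C=C(C[Si](C)(C)C)C(=O)C1)[C@@H]2[C@](C)(C(=O)O3)[C@H]4OC(C)(C)O[C@H]4C[C@@]23C(Cl)C(C)O | intermediate
29 | α-chloro methyl ketone (C9 chloride, C11 ketone) | COC(=O)[C@H]([C@H]1C=C(C[Si](C)(C)C)C(=O)C1)[C@@H]2[C@](C)(C(=O)O3)[C@H]4OC(C)(C)O[C@H]4C[C@@]23C(Cl)C(C)=O | intermediate
30 | kinetic bis(silyl enol ether): cross-conjugated 2-silyloxydiene with sp3 C8 | COC(=O)[C@H]([C@H]1C=C(C[Si](C)(C)C)C(O[Si](C)(C)C(C)(C)C)=C1)[C@@H]2[C@](C)(C(=O)O3)[C@H]4OC(C)(C)O[C@H]4C[C@@]23C(Cl)C(=C)O[Si](C)(C)C(C)(C)C | intermediate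
31 | key-step precursor: ring A lactone acetonide, C6-linked 1-silyloxy-2-(silylmethyl)cyclopentadiene, C10 arm CHCl–C(OTBS)=CH2 | COC(=O)[C@H](C1=CC(C[Si](C)(C)C)=C(O[Si](C)(C)C(C)(C)C)C1)[C@@H]2[C@](C)(C(=O)O3)[C@H]4OC(C)(C)O[C@H]4C[C@@]23C(Cl)C(=C)O[Si](C)(C)C(C)(C)C | intermediate
32 | 2-silyloxyallyl cation (C9–C11–C12) as triflate | COC(=O)[C@H](C1=CC(C[Si](C)(C)C)=C(O[Si](C)(C)C(C)(C)C)C1)[C@@H]2[C@](C)(C(=O)O3)[C@H]4OC(C)(C)O[C@H]4C[C@@]23[CH+]C(=C)O[Si](C)(C)C(C)(C)C.[O-]S(=O)(=O)C(F)(F)F | intermediate
33 | pentacyclic 11-ketone with C15=C16 allylsilane, C13 silyl ether, acetonide, 7-methyl ester | C[Si](C)(C)CC1=C[C@]23C[C@@]1(O[Si](C)(C)C(C)(C)C)CC(=O)[C@H]2[C@@]12C[C@@H]4OC(C)(C)O[C@@H]4[C@@](C)(C(=O)O1)[C@H]2[C@@H]3C(=O)OC | intermediate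
34 | 11-alcohol of 33 | C[Si](C)(C)CC1=C[C@]23C[C@@]1(O[Si](C)(C)C(C)(C)C)CC(O)[C@H]2[C@@]12C[C@@H]4OC(C)(C)O[C@@H]4[C@@](C)(C(=O)O1)[C@H]2[C@@H]3C(=O)OC | intermediate
35 | 11-O-phenoxythiocarbonyl derivative of 34 | C[Si](C)(C)CC1=C[C@]23C[C@@]1(O[Si](C)(C)C(C)(C)C)CC(OC(=S)Oc5ccccc5)[C@H]2[C@@]12C[C@@H]4OC(C)(C)O[C@@H]4[C@@](C)(C(=O)O1)[C@H]2[C@@H]3C(=O)OC | intermediate
36 | 11-deoxy allylsilane | C[Si](C)(C)CC1=C[C@]23C[C@@]1(O[Si](C)(C)C(C)(C)C)CC[C@H]2[C@@]12C[C@@H]4OC(C)(C)O[C@@H]4[C@@](C)(C(=O)O1)[C@H]2[C@@H]3C(=O)OC | intermediate
37 | 13-O-tert-butyldimethylsilyl ether 2,3-acetonide 7-methyl ester of 39 | C=C1C[C@]23C[C@@]1(O[Si](C)(C)C(C)(C)C)CC[C@H]2[C@@]12C[C@@H]4OC(C)(C)O[C@@H]4[C@@](C)(C(=O)O1)[C@H]2[C@@H]3C(=O)OC | intermediate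
38 | 7-methyl ester of 39 with free 2β,3β,13-triol | C=C1C[C@]23C[C@@]1(O)CC[C@H]2[C@@]12C[C@H](O)[C@H](O)[C@@](C)(C(=O)O1)[C@H]2[C@@H]3C(=O)OC | intermediate
39 | 2β,3β,13-trihydroxy-20-norgibberell-16-ene-7,19-dioic acid 19,10-lactone (ent-2α,3α,10,13-tetrahydroxy-20-norgibberell-16-ene-7,19-dioic acid 19,10-lactone; the gibberellin numbered eight in the A series) | C=C1C[C@]23C[C@@]1(O)CC[C@H]2[C@@]12C[C@H](O)[C@H](O)[C@@](C)(C(=O)O1)[C@H]2[C@@H]3C(=O)O | target

## Step count and least certain steps

Total step count: 29. Longest linear sequence: 29 steps (from 1 to 39).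

Step 23 (key step, Proposed new method). What may go wrong: capture of cation 32 at C9 by triflate, or loss of silicon from O11, before C8 reaches C9, because C9 is neopentyl and sits next to the acyloxy-bearing C10. Other risks are reaction of the isomeric 2-silyloxy diene through C16, closure of the second bond onto C15, and addition to the β face of the forming ring B. Fallback, with known reactions only: it sets out from chlorohydrin 28 and comes back to the route at 33. K2CO3 in MeCN closes the C9–C11 epoxide F1 . KOt-Bu in THF then generates the extended dienolate of the cyclopentenone, whose γ-carbon C8 opens the epoxide at C9 in a 5-exo alkylation; this gives the ring B closed hydroxy enone F2 . Dess–Martin oxidation gives the ring B closed methyl ketone F3 . LiN(SiMe3)2 at −78 °C forms the methyl ketone enolate, which adds to the C13 carbonyl in an intramolecular aldol reaction, and TBSOTf in the same flask silylates the tertiary alkoxide to give 33.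

Step 22. What may go wrong: enolisation of the chloro ketone toward C9, whose hydrogen is the more acidic one, which leads to an unreactive chloro enol ether or to loss of the lactone by β-elimination. The diene may also fail to leave the cross-conjugated form. Fallback: it sets out from 29 and comes back at 33 without passing through 31. One equivalent of TBSOTf with Et3N at −78 °C silylates only the more basic cyclopentenone carbonyl and gives the mono(silyl dienol ether) F4 . Et3N in CF3CH2OH then enolises the free chloro ketone on the methyl side and chloride leaves from C9, which releases the free oxyallyl cation; the cycloaddition gives 33.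

Step 12. What may go wrong: poor discrimination between chair and boat transition states, which would form the C6 epimer beside 20. A wrong C6 would put the ester on the α face and work against the facial selectivity of step 23. Fallback: it sets out from 20 mixed with its C6 epimer F5 and comes back at 20. I2 and NaHCO3 convert the mixture into the cis-fused γ-iodolactone F6 and its C6 epimer F7 . Catalytic KOt-Bu in THF at −20 °C equilibrates the lactone α-carbon C6 toward F6 , which carries ring A on the convex face and has the required configuration. Zn in AcOH opens the iodolactone back to 20. C6 also remains correctable by base after ring B is closed, since the natural ester is the stable one.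

Step 14. What may go wrong: hydrogen abstraction at the tertiary C8–H, or oxygen delivery to C15, either of which leads to a regioisomeric enone. Fallback: it sets out from 21 and comes back at 22. SeO2 (cat.) with t-BuOOH hydroxylates C13 through an ene reaction and [2,3]-shift, which cannot transpose the alkene, and gives the C13 allylic alcohol F8 . MnO2 oxidises only this allylic alcohol and gives 22.

## Further compounds

F1 | step 23 | C9–C11 epoxide of the C10 arm | COC(=O)[C@H]([C@H]1C=C(C[Si](C)(C)C)C(=O)C1)[C@@H]2[C@](C)(C(=O)O3)[C@H]4OC(C)(C)O[C@H]4C[C@@]23C5OC5C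
F2 | step 23 | ring B closed hydroxy enone (C8 quaternary, C9 bears CH(OH)CH3) | C[Si](C)(C)CC1=C[C@]2(CC1=O)[C@@H](C(C)O)[C@@]34C[C@@H]5OC(C)(C)O[C@@H]5[C@@](C)(C(=O)O3)[C@H]4[C@@H]2C(=O)OC
F3 | step 23 | ring B closed diketone (C9 acetyl, C13 enone carbonyl) | C[Si](C)(C)CC1=C[C@]2(CC1=O)[C@@H](C(C)=O)[C@@]34C[C@@H]5OC(C)(C)O[C@@H]5[C@@](C)(C(=O)O3)[C@H]4[C@@H]2C(=O)OC
F4 | step 22 | mono(silyl dienol ether) with free α-chloro ketone | COC(=O)[C@H](C1=CC(C[Si](C)(C)C)=C(O[Si](C)(C)C(C)(C)C)C1)[C@@H]2[C@](C)(C(=O)O3)[C@H]4OC(C)(C)O[C@H]4C[C@@]23C(Cl)C(C)=O
F5 | step 12 | C6 epimer of 20 | OC(=O)[C@@H]([C@H]1C=CCC1)[C@@H]2[C@](C)(C(=O)O3)[C@@H](O)CC[C@@]23C(Cl)C(C)O[Si](CC)(CC)CC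
F6 | step 12 | cis-fused γ-iodolactone of 20 (C7 to C15, iodine on C16, ring A on the convex face) | O=C1O[C@H]2[C@H](I)CC[C@H]2[C@@H]1[C@@H]3[C@](C)(C(=O)O4)[C@@H](O)CC[C@@]34C(Cl)C(C)O[Si](CC)(CC)CC
F7 | step 12 | C6 epimer of F6 | O=C1O[C@H]2[C@H](I)CC[C@H]2[C@H]1[C@@H]3[C@](C)(C(=O)O4)[C@@H](O)CC[C@@]34C(Cl)C(C)O[Si](CC)(CC)CC
F8 | step 14 | C13 allylic alcohol of 21 | COC(=O)[C@H]([C@H]1C=CC(O)C1)[C@@H]2[C@](C)(C(=O)O3)[C@@H](O)CC[C@@]23C(Cl)C(C)O[Si](CC)(CC)CC
A1 | alternative 1 | 13-hydroxy ring-B-contracted 7-aldehyde 19-methyl ester with C20 retained | C=C1C[C@]23C[C@@]1(O)CC[C@H]2[C@]2(C)CCC[C@@](C)(C(=O)OC)[C@H]2[C@@H]3C=O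
A2 | alternative 1 | steviol | C=C1C[C@]23C[C@@]1(O)CC[C@H]2[C@]2(C)CCC[C@@](C)(C(=O)O)[C@H]2CC3
A3 | alternative 2 | 19-acid with a C1=C10 alkene in ring A and with C4 and C5 set | C=C1C[C@]23C[C@@]1(O[Si](C)(C)C(C)(C)C)CC[C@H]2C2=C[C@@H]4OC(C)(C)O[C@@H]4[C@@](C)(C(=O)O)[C@H]2[C@@H]3CO[Si](C)(C)C(C)(C)C
A4 | alternative 3 | 2-O-tert-butyldimethylsilyl ether 7-methyl ester of the target 39 | C=C1C[C@]23C[C@@]1(O)CC[C@H]2[C@@]12C[C@H](O[Si](C)(C)C(C)(C)C)[C@H](O)[C@@](C)(C(=O)O1)[C@H]2[C@@H]3C(=O)OC
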